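## Retrosynthetic overview

1. Last C–C bond: the linker C(sp3)–C(sp2) bond (chromene‑CH2CH2–CH=C(Me)) is made by a Pd‑catalysed Negishi coupling of a chromenyl‑ethylzinc (fragment A) with a butenolide (E)‑vinyl iodide (fragment B), followed by desilylation.
2. Fragment A: the 2H‑chromene ring and its quaternary C2 are made by a Pd‑catalysed enantioselective, redox‑neutral allylic C–H etherification of an allyl‑toluquinone, which comes from o‑cresol and an (E)‑allylic bromide (Zr carboalumination of butynol).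
3. Fragment B: the butenolide ring is closed by RCM of a 2‑alkylacrylate of an (R)‑vinyl carbinol; the carbinol stereocentre comes from (R)‑epichlorohydrin and the (E)‑vinyl iodide from Zr carboalumination/iodination.
4. Ring order: chromene (step 6) and butenolide (step 18) are built independently and joined in step 19.

Assumption: CIP descriptors were derived from the given SMILES (butenolide C5 = R, chromene C2 = S). The ligand antipode in step 6 is the one that delivers (S), chosen by screening both.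

## Route

**Fragment A**

Step 1
Reactants: 1, but‑3‑yn‑1‑ol
Product: 2, tert‑butyl(but‑3‑yn‑1‑yloxy)dimethylsilane
Conditions: TBSCl, imidazole, CH2Cl2, 0 °C → rt
Reagents that add atoms: TBSCl, CC(C)(C)[Si](C)(C)Cl
Why: Standard silylation of a primary alcohol so the oxygen survives the organoaluminium, phenoxide and quinone chemistry.

Step 2
Reactants: 2
Product: 3, (E)‑5‑[(tert‑butyldimethylsilyl)oxy]‑3‑methylpent‑2‑en‑1‑ol
Conditions: AlMe3, Cp2ZrCl2 (0.2 equiv), CH2Cl2, rt; then n‑BuLi, THF, −78 → 0 °C; (CH2O)n, rt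
Reagents that add atoms: trimethylaluminium, C[Al](C)C; paraformaldehyde, C=O
Why: Negishi Zr‑catalysed syn‑carboalumination places Me on the internal carbon with >98% E; the alkenyl alanate is trapped by formaldehyde with retention of geometry.

Step 3
Reactants: 3
Product: 4, (E)‑[(5‑bromo‑3‑methylpent‑3‑en‑1‑yl)oxy](tert‑butyl)dimethylsilane
Conditions: MsCl, Et3N, CH2Cl2, −40 °C; then LiBr, THF, 0 °C
Reagents that add atoms: lithium bromide, [Li+].[Br-]
Why: Mesylation and SN2 bromide displacement gives the primary allylic bromide without E/Z or allylic scrambling and without touching the TBS ether.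

Step 4
Reactants: 5, o‑cresol (3 equiv); 4
Product: 6, 2‑{(E)‑5‑[(tert‑butyldimethylsilyl)oxy]‑3‑methylpent‑2‑en‑1‑yl}‑6‑methylphenol
Conditions: NaH, toluene, 0 °C → rt (excess cresol removed by dilute NaOH wash)
Reagents that add atoms: none
Why: Ortho C‑alkylation of a sodium phenoxide ion pair in a non‑polar solvent (SN2 at the primary allylic carbon, E retained); the only free ortho position of o‑cresol is C6.

Step 5
Reactants: 6
Product: 7, 2‑{(E)‑5‑[(tert‑butyldimethylsilyl)oxy]‑3‑methylpent‑2‑en‑1‑yl}‑6‑methylcyclohexa‑2,5‑diene‑1,4‑dione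
Conditions: (KSO3)2NO, KH2PO4, acetone/H2O, rt, dark
Reagents that add atoms: Fremy's salt, [K+].[K+].[O]N(S(=O)(=O)[O-])S(=O)(=O)[O-]
Why: Teuber oxidation of a 2,6‑disubstituted phenol with a free para position gives the p‑quinone cleanly; the trisubstituted alkene and TBS ether are inert.

Step 6
Reactants: 7
Product: 8, (S)‑2‑{2‑[(tert‑butyldimethylsilyl)oxy]ethyl}‑2,8‑dimethyl‑2H‑chromen‑6‑ol
Conditions: Pd2(dba)3 (2.5 mol %), chiral H8‑BINOL phosphoramidite L* (6 mol %), 2‑fluorobenzoic acid (20 mol %), toluene, 30 °C, Ar, dark, no amine base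
Reagents that add atoms: none
Why: Proposed new method: a redox‑neutral Pd‑catalysed enantioselective intramolecular allylic C–H etherification in which the substrate's own 2,6‑dialkyl‑p‑quinone is the oxidant. With ArCO2H it re‑oxidises L*Pd(0) to L*Pd(II) and becomes the allyl‑hydroquinone; Pd(II) then cleaves the doubly activated (allylic and ring‑benzylic) C–H to an η3‑allyl, and the ortho OH attacks the tertiary allyl terminus in the only possible 6‑membered closure, forming the O–C2 bond and the quaternary centre under ligand control (the pure E alkene fixes the syn/anti pattern, so one ligand antipode gives one enantiomer) and returning Pd(0). The closest known reactions are Pd/phosphoramidite/benzoquinone asymmetric allylic C–H oxidation to chromans, Pd π‑allyl 6‑endo closure to 2‑aryl‑2H‑chromenes, Pd(II) 6‑endo Wacker cyclisation of 2‑geranylphenols, and the racemic amine‑mediated prenylquinone → chromenol isomerisation.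

Step 7
Reactants: 8
Product: 9, tert‑butyl{2‑[(S)‑2,8‑dimethyl‑6‑(triisopropylsilyloxy)‑2H‑chromen‑2‑yl]ethoxy}dimethylsilane
Conditions: TIPSCl, imidazole, DMF, rt
Reagents that add atoms: TIPSCl, CC(C)[Si](Cl)(C(C)C)C(C)C
Why: Silylation of the unhindered phenol removes the acidic proton before organozinc formation; aryl‑OTIPS is orthogonal to the alkyl‑OTBS.

Step 8
Reactants: 9
Product: 10, 2‑[(S)‑2,8‑dimethyl‑6‑(triisopropylsilyloxy)‑2H‑chromen‑2‑yl]ethan‑1‑ol
Conditions: CSA (10 mol %), MeOH/CH2Cl2, 0 °C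
Reagents that add atoms: none
Why: Mild acidic methanolysis cleaves a primary alkyl TBS ether much faster than an aryl TIPS ether and leaves the chromene intact.

Step 9
Reactants: 10
Product: 11, (S)‑2‑(2‑iodoethyl)‑2,8‑dimethyl‑6‑(triisopropylsilyloxy)‑2H‑chromene
Conditions: I2, PPh3, imidazole, CH2Cl2, 0 °C, dark
Reagents that add atoms: iodine, II
Why: Appel iodination of a primary alcohol; the stereocentre is a remote quaternary carbon and is unaffected.

**Fragment B**

Step 10
Reactants: 12, (R)‑epichlorohydrin; 13, ethynyltrimethylsilane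
Product: 14, (R)‑1‑chloro‑5‑(trimethylsilyl)pent‑4‑yn‑2‑ol
Conditions: n‑BuLi, then BF3·OEt2, THF, −78 °C
Reagents that add atoms: none
Why: BF3‑promoted acetylide opening (Yamaguchi) at the terminal epoxide carbon; the chiral‑pool stereocentre is not touched.

Step 11
Reactants: 14
Product: 15, (R)‑6‑(trimethylsilyl)hex‑1‑en‑5‑yn‑3‑ol
Conditions: Me3S+ I− (4 equiv), n‑BuLi (4 equiv), THF, −20 °C → rt
Reagents that add atoms: trimethylsulfonium iodide, C[S+](C)C.[I-]
Why: Dimethylsulfonium methylide closes the chlorohydrin to the epoxide, opens it at CH2 and eliminates Me2S to give the vinyl carbinol (one‑carbon epoxide → allylic alcohol homologation); the carbinol centre is retained.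

Step 12
Reactants: 15
Product: 16, (R)‑hex‑1‑en‑5‑yn‑3‑ol
Conditions: K2CO3, MeOH, rt
Reagents that add atoms: none
Why: Standard protodesilylation of a C‑silyl alkyne.

Step 13
Reactants: 16
Product: 17, (3R,5E)‑6‑iodo‑5‑methylhexa‑1,5‑dien‑3‑ol
Conditions: AlMe3 (3 equiv), Cp2ZrCl2 (0.3 equiv), CH2Cl2, 0 °C → rt; then I2, THF, −30 °C
Reagents that add atoms: trimethylaluminium, C[Al](C)C; iodine, II
Why: Negishi carboalumination is selective for the alkyne over the terminal alkene (the OH is masked in situ as its aluminium alkoxide), and iodinolysis with retention gives the E‑vinyl iodide.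

Step 14
Reactants: 18, methyl acetoacetate; 19, 5‑bromo‑2‑methylpent‑2‑ene
Product: 20, methyl 2‑acetyl‑6‑methylhept‑5‑enoate (racemic)
Conditions: NaH, THF/DMF, 0 °C; then 19, NaI (cat.), 60 °C
Reagents that add atoms: none
Why: Standard C‑alkylation of a β‑keto ester enolate with a primary bromide.

Step 15
Reactants: 20
Product: 21, methyl 6‑methyl‑2‑methylidenehept‑5‑enoate
Conditions: LiHMDS, THF, −78 °C; (CH2O)n, −78 °C → rt
Reagents that add atoms: paraformaldehyde, C=O
Why: Deacetylative α‑methylenation: aldol addition to formaldehyde, acetyl transfer to the new alkoxide and loss of acetate give the 2‑substituted acrylate.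

Step 16
Reactants: 21
Product: 22, 6‑methyl‑2‑methylidenehept‑5‑enoic acid
Conditions: LiOH, THF/MeOH/H2O, rt
Reagents that add atoms: lithium hydroxide, [Li+].[OH-]
Why: Plain saponification of a methyl ester.

Step 17
Reactants: 17; 22
Product: 23, (3R,5E)‑6‑iodo‑5‑methylhexa‑1,5‑dien‑3‑yl 6‑methyl‑2‑methylidenehept‑5‑enoate
Conditions: DCC, DMAP (cat.), CH2Cl2, 0 °C → rt
Reagents that add atoms: none
Why: Steglich esterification acylates the carbinol oxygen with retention at carbon.

Step 18
Reactants: 23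
Product: 24, (R)‑5‑[(E)‑3‑iodo‑2‑methylprop‑2‑en‑1‑yl]‑3‑(4‑methylpent‑3‑en‑1‑yl)furan‑2(5H)‑one
Conditions: Grubbs II (5–10 mol %), CH2Cl2 (5 mM), 40 °C
Reagents that add atoms: none
Why: Ring‑closing metathesis between the terminal vinyl and the 1,1‑disubstituted acrylate alkene forms the five‑membered butenolide with loss of ethylene; the trisubstituted prenyl and vinyl iodide alkenes react far more slowly.

**Union**

Step 19
Reactants: 11 (1.3 equiv); 24
Product: 25, (R)‑5‑{(E)‑5‑[(S)‑2,8‑dimethyl‑6‑(triisopropylsilyloxy)‑2H‑chromen‑2‑yl]‑2‑methylpent‑2‑en‑1‑yl}‑3‑(4‑methylpent‑3‑en‑1‑yl)furan‑2(5H)‑one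
Conditions: 11, Zn dust (BrCH2CH2Br/TMSCl‑activated), LiCl, THF, 40 °C; then 24, Pd(dppf)Cl2 (5 mol %), THF, rt → 45 °C, dark
Reagents that add atoms: none
Why: Negishi C(sp3)–C(sp2) cross‑coupling: the primary alkylzinc iodide is non‑basic and non‑nucleophilic toward the butenolide (the γ‑H stereocentre and lactone survive), dppf suppresses β‑hydride elimination, and the vinyl iodide couples with retention of E geometry.

Step 20
Reactants: 25
Product: 26, tuberatolide B, (R)‑5‑{(E)‑5‑[(S)‑6‑hydroxy‑2,8‑dimethyl‑2H‑chromen‑2‑yl]‑2‑methylpent‑2‑en‑1‑yl}‑3‑(4‑methylpent‑3‑en‑1‑yl)furan‑2(5H)‑one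
Conditions: TBAF, AcOH (1.2 equiv each), THF, 0 °C, dark
Reagents that add atoms: none
Why: Fluoride cleaves the aryl silyl ether rapidly, and AcOH buffering prevents epimerisation at the butenolide γ‑carbon and phenoxide oxidation.

Stereochemistry: butenolide C5 (R) comes from (R)‑epichlorohydrin and is never broken or exposed to unbuffered base. Chromene C2 (S) is set in step 6; it is a quaternary centre, and the chromenes are kept from UV light to avoid photochemical ring‑opening. The E‑alkene comes from step 13 and is retained in step 19. If step 6 gives less than 98% ee, 8 or 9 is enriched by chiral‑phase chromatography before the union, so that 26 is not contaminated with its C2 epimer.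

## Compound list

1 | but‑3‑yn‑1‑ol | C#CCCO | starting material
2 | tert‑butyl(but‑3‑yn‑1‑yloxy)dimethylsilane | C#CCCO[Si](C)(C)C(C)(C)C | intermediate
3 | (E)‑5‑(TBSO)‑3‑methylpent‑2‑en‑1‑ol | CC(C)(C)[Si](C)(C)OCC/C(C)=C/CO | intermediate
4 | (E)‑1‑bromo‑5‑(TBSO)‑3‑methylpent‑2‑ene | CC(C)(C)[Si](C)(C)OCC/C(C)=C/CBr | intermediate
5 | o‑cresol | Cc1ccccc1O | starting material
6 | 2‑[(E)‑5‑(TBSO)‑3‑methylpent‑2‑enyl]‑6‑methylphenol | Cc1cccc(C/C=C(C)/CCO[Si](C)(C)C(C)(C)C)c1O | intermediate
7 | 2‑[(E)‑5‑(TBSO)‑3‑methylpent‑2‑enyl]‑6‑methyl‑1,4‑benzoquinone | CC1=CC(=O)C=C(C/C=C(C)/CCO[Si](C)(C)C(C)(C)C)C1=O | intermediate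
8 | (S)‑2‑[2‑(TBSO)ethyl]‑2,8‑dimethyl‑2H‑chromen‑6‑ol | CC(C)(C)[Si](C)(C)OCC[C@@]1(C)C=Cc2cc(O)cc(C)c2O1 | intermediate
9 | (S)‑2‑[2‑(TBSO)ethyl]‑2,8‑dimethyl‑6‑(TIPSO)‑2H‑chromene | CC(C)(C)[Si](C)(C)OCC[C@@]1(C)C=Cc2cc(O[Si](C(C)C)(C(C)C)C(C)C)cc(C)c2O1 | intermediate
10 | 2‑[(S)‑2,8‑dimethyl‑6‑(TIPSO)‑2H‑chromen‑2‑yl]ethanol | OCC[C@@]1(C)C=Cc2cc(O[Si](C(C)C)(C(C)C)C(C)C)cc(C)c2O1 | intermediate
11 | (S)‑2‑(2‑iodoethyl)‑2,8‑dimethyl‑6‑(TIPSO)‑2H‑chromene | ICC[C@@]1(C)C=Cc2cc(O[Si](C(C)C)(C(C)C)C(C)C)cc(C)c2O1 | intermediate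
12 | (R)‑epichlorohydrin | ClC[C@H]1CO1 | starting material
13 | ethynyltrimethylsilane | C#C[Si](C)(C)C | starting material
14 | (R)‑1‑chloro‑5‑(trimethylsilyl)pent‑4‑yn‑2‑ol | ClC[C@H](O)CC#C[Si](C)(C)C | intermediate
15 | (R)‑6‑(trimethylsilyl)hex‑1‑en‑5‑yn‑3‑ol | C=C[C@H](O)CC#C[Si](C)(C)C | intermediate
16 | (R)‑hex‑1‑en‑5‑yn‑3‑ol | C=C[C@H](O)CC#C | intermediate
17 | (3R,5E)‑6‑iodo‑5‑methylhexa‑1,5‑dien‑3‑ol | C=C[C@H](O)C/C(C)=C/I | intermediate
18 | methyl acetoacetate | CC(=O)CC(=O)OC | starting material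
19 | 5‑bromo‑2‑methylpent‑2‑ene | CC(C)=CCCBr | starting material
20 | methyl 2‑acetyl‑6‑methylhept‑5‑enoate (racemic) | CC(=O)C(CCC=C(C)C)C(=O)OC | intermediate
21 | methyl 6‑methyl‑2‑methylidenehept‑5‑enoate | C=C(CCC=C(C)C)C(=O)OC | intermediate
22 | 6‑methyl‑2‑methylidenehept‑5‑enoic acid | C=C(CCC=C(C)C)C(=O)O | intermediate
23 | (3R,5E)‑6‑iodo‑5‑methylhexa‑1,5‑dien‑3‑yl 6‑methyl‑2‑methylidenehept‑5‑enoate | C=C(CCC=C(C)C)C(=O)O[C@@H](C=C)C/C(C)=C/I | intermediate
24 | (R)‑5‑[(E)‑3‑iodo‑2‑methylallyl]‑3‑(4‑methylpent‑3‑enyl)furan‑2(5H)‑one | CC(C)=CCCC1=C[C@@H](C/C(C)=C/I)OC1=O | intermediate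
25 | 6‑O‑TIPS tuberatolide B | CC(C)=CCCC1=C[C@@H](C/C(C)=C/CC[C@@]2(C)C=Cc3cc(O[Si](C(C)C)(C(C)C)C(C)C)cc(C)c3O2)OC1=O | intermediate
26 | tuberatolide B | CC(C)=CCCC1=C[C@@H](C/C(C)=C/CC[C@@]2(C)C=Cc3cc(O)cc(C)c3O2)OC1=O | target

## Totals and risks

Total steps: 20.
Longest linear sequence: 11 (steps 1–9, 19, 20), which is 0.55 of the total.

Steps most likely to fail:

1. Step 6 (proposed new cycloisomerisation). Risks are low ee from the competing uncatalysed quinone‑methide/oxa‑6π pathway and sluggish C–H cleavage at a trisubstituted alkene. Fallback (known chemistry): isomerise 7 to racemic 8 with hot pyridine (the established prenylquinone → chromenol rearrangement), silylate, and separate the enantiomers of 9 by preparative chiral‑phase HPLC/SFC.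
2. Step 4 (ortho C‑allylation of o‑cresol). Risks are O‑allylation, para attack and SN2′ products. Fallback: protect o‑cresol as its MOM ether, ortho‑lithiate (n‑BuLi/TMEDA), transmetalate to copper, allylate with 4, and remove the MOM group with acid.
3. Step 18 (RCM to the trisubstituted butenolide). Risks are a slow closure onto the 1,1‑disubstituted acrylate and competing metathesis at the prenyl alkene. Fallback: avoid metathesis by carboaluminating/iodinating (R)‑1‑chloropent‑4‑yn‑2‑ol, closing it to the epoxide, opening that with the dianion of 2‑(phenylthio)‑6‑methylhept‑5‑enoic acid, lactonising, and forming the butenolide by sulfoxide formation (mCPBA) and thermal syn‑elimination.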